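**Ledger first.** Keep one ledger: each J charged stands as J, J.Z or Z.J.Z, and the three fractions sum to one. Then count turnovers: let n be the area under Z against time, multiplied by the rate constant of J + Z.

    Z + Q → Z.Q (k1 = 1.4 × 10⁻⁴ M⁻¹ s⁻¹)
    Z ⇌ G, rate k2*([Z] - [G]/K2) per volume of the first phase (K2 = 5.3, k2 = 0.0036 s⁻¹)
    J + Z → J.Z (k3 = 2.3 × 10⁻⁴ M⁻¹ s⁻¹)
    Z + J.Z → Z.J.Z (k4 = 5.4 × 10⁻⁵ M⁻¹ s⁻¹)
    2 Z → Z2 (k5 = 0.0016 M⁻¹ s⁻¹)

J 0.80 M; G 1.44 M; Q 0.400 M; time 5.0 h; volume of the second phase over the first 2.0

- a doubled species enters its step squared and goes two at a time
- in the second phase: G; everything else is in the first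
- charges count per volume of the first phase; a concentration in a rate is the amount of a species over the volume of its own phase; every rate counts per litre of the first phase
- run time (flask): 5.0 h

1. J.Z at 5.0 h, in percent of the J charged
2. the change that raises the amount of J.Z at 5.0 h, in percent of the J charged most ("none" if none brings more than 2 percentage points) (beta / delta / none)
3. amount of J.Z at 5.0 h, in percent of the J charged, after delta

**Main step.** Run J + Z by itself, with G feeding Z. At partition balance Z holds 8.62% of the G charge; hold Z there, and J falls pseudo-first-order through 0.514 turnovers, which puts J.Z at 40.2% on this first reckoning.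

**Add drains.** Now let Z leave. J and Q at their charges take Z at the first-order rate w = 0.864 h⁻¹, and with pairing of Z at its balance level the total is 2.29 h⁻¹. Transfer is faster than this drain, and Z lags behind balance: the charge now stands at D = 13.5 times Z, not 11.6.

**Add depletion.** The G store sinks too. Hold J, Q and D at these values and integrate, with κ the constant of J + Z, k that of pairing, C the G charge and t the time:

n = κ(D/2k) ln(1 + (2kC/Dw)(1 − exp(−wt/D)))

This gives the turnover count 0.319. Z + J.Z has a smaller constant than J + Z but still removes some J.Z, so with λ its constant, J.Z = κ/(κ−λ) × (exp(−λn/κ) − exp(−n)). My figure is 26.3%.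

**Both changes.** Delta halves the lag, so D becomes 12.5, n becomes 0.333, and J.Z becomes 27.2%. Beta gives D = 14.6 and n = 0.540, so J.Z becomes 39.0%. Beta reckons to more J.Z than delta, so I pick beta.

**The forecast.** The forecast gives 27%, 27.7% after delta and beta as the best change, holding that “doubling G raises Z greatly”.

**The result.** The flask gives 27.0%, 27.6% after delta, and beta as the best change, worth 14 percentage points. J stands at 71.9% at 5.00 h, which reads as 0.330 turnovers against my 0.319. Now carry the count to the neighbour flask read at 3.0 h: n reckons to 0.216, so my figures there are 80.6% J and 18.9% J.Z. That neighbour flask holds 80.3% J and 19.2% J.Z.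

All constants come from no measurement, and the outcome is calculated.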